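**The pitfall.** I nearly asked which flask ran faster, and that would have favoured the warm one, but the real question was who takes the starting material, the limiting reagent, at each level of its concentration.

in all of them: starting material 18 mM; second substrate 4.00 equiv; free enzyme 0.042 mol%; time 3.0 d
- blue: temperature 37 °C
- teal: temperature 7 °C

1. the flask with the highest amount of target, in percent of the starting material charged ("all alike" if they lie within 1.5 percentage points) (blue / teal / all alike)
2. final target, as a percentage of the starting material charged, in blue
3. final target, as a percentage of the starting material charged, in teal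

- percentages count the starting material that a species holds: one homo dimer counts as two
- two of one species on the left: rate k times its square, two consumed each time
- all constants are for 37 °C and move with temperature by the activation energies and enthalpies

    free enzyme → unfolded enzyme (k1 = 0.0124 h⁻¹, Ea1 = 225 kJ mol⁻¹)
    starting material + free enzyme ⇌ first complex (K2 = 293 L mol⁻¹, k2 = 2.47 × 10⁶ L mol⁻¹ h⁻¹, Ea2 = 48.0 kJ mol⁻¹, ΔH2 = −39.0 kJ mol⁻¹)
    first complex → loaded enzyme + first product (k3 = 628 h⁻¹, Ea3 = 83.0 kJ mol⁻¹)
    second substrate + loaded enzyme ⇌ second complex (K4 = 9.2 L mol⁻¹, k4 = 2.13 × 10⁵ L mol⁻¹ h⁻¹, Ea4 = 39.0 kJ mol⁻¹, ΔH4 = −57.0 kJ mol⁻¹)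
    second complex → free enzyme + target (k5 = 355 h⁻¹, Ea5 = 71.0 kJ mol⁻¹)
    starting material + second substrate → uncatalysed product (k6 = 0.843 L mol⁻¹ h⁻¹, Ea6 = 59.0 kJ mol⁻¹)
    2 starting material → homo dimer (k7 = 65.4 L mol⁻¹ h⁻¹, Ea7 = 61.0 kJ mol⁻¹)
    (constants at 37 °C)

**Enzyme capacity.** The enzyme charge was 0.00756 mM, and I held c(second substrate) at its charge of 72.0 mM. In blue, the second substrate reaches half-occupancy at 110 mM. One round therefore lasts the life of the first complex plus the life of the second complex, stretched by one plus that level over c(second substrate), which comes to 31.4 s. That gave a capacity of 0.866 mM h⁻¹.

**The crossing.** The homo dimer step uses starting material at twice its constant times the square of c(starting material), so its demand falls steeply while the enzyme holds its pace. In blue the two meet at 2.57 mM, and this level, where the dimer's consumption equals the enzyme's capacity, is the crossing concentration.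

**Blue ledger.** At the charge, the dimer step demands 42.4 mM h⁻¹, far more than the enzyme's capacity. The fall to the crossing takes about 2.55 h, much shorter than the enzyme's unfolding half-life of 55.9 h. In that time I booked 2.21 mM to the enzyme and about 0.903 mM to the uncatalysed product, with 12.3 mM of starting material to the homo dimer. Of the 2.57 mM left at the crossing I gave the enzyme half, a rough share, so the books closed at 19.4% target in blue.

**Teal ledger.** Cooling cuts the capacity of teal to 0.0677 mM h⁻¹, by a factor of 12.8. But the dimer constant falls by a factor of 12.6, to 5.19 L mol⁻¹ h⁻¹. The crossing in teal therefore stays at 2.55 mM, about the same as in blue. The same books gave 19.3% in teal, a gap of 0.10 percentage points, so I expected the flasks to be alike. I reckoned that teal would reach its crossing after 32.4 h and that the remainder would need 37.7 h at capacity, just inside the 72 h allowed.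

**The result.** The forecast gave 17.3% in blue and 17.9% in teal, answered all alike, and held that “the target is set by partitioning”, with figures lower than mine. The flasks gave 17.4% in blue and 18.0% in teal, hence all alike, so my ledger ran 2 points high in blue.

**Main loss.** The main reason the target in blue stops where it does is the homo dimer step: in the blue run without that step the target reaches 64.0% instead of 17.4%. The target in blue stands at 1.21 times its crossing concentration. For the neighbour of blue, charged with 0.011 mol% of free enzyme, I reckoned a crossing at 1.32 mM, which at that ratio points to 8.89%, and that neighbour holds 7.97%.

All constants are assumed; no experiment stands behind them.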